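Count the catalyst's turns first, because in these flasks the yield is turns made against turns needed.

common to all: free catalyst 0.95 mM
- cedar: starting material 0.095 M (fed, over 2.50 min); partner 0.143 M; time 2.5 min; all but starting material at the start; starting material goes in evenly over 2.50 min, the run ends at 2.5 min
- oak: starting material 0.095 M; partner 0.143 M; a single well-mixed tank run continuously and read at steady state, 2.5 min in it on average
- ash: starting material 0.095 M; partner 0.143 M (fed, over 2.50 min); time 2.5 min; all but partner at the start; partner goes in evenly over 2.50 min, the run ends at 2.5 min
- elm: starting material 0.095 M; partner 0.143 M; time 2.5 min; everything together in a closed stirred flask, run for 2.5 min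

    catalyst intermediate B → catalyst intermediate C (k1 = 80 s⁻¹)
    catalyst intermediate C ⇌ free catalyst + product (K2 = 0.075 M, k2 = 1.3 s⁻¹)
    free catalyst + product ⇌ idle complex (K3 = 3.6 M⁻¹, k3 = 0.31 M⁻¹ s⁻¹)
    starting material + catalyst intermediate A ⇌ catalyst intermediate B (K4 = 5.6 M⁻¹, k4 = 410 M⁻¹ s⁻¹)
    partner + free catalyst ⇌ catalyst intermediate A (K5 = 15 M⁻¹, k5 = 26 M⁻¹ s⁻¹)
    catalyst intermediate A → spent catalyst (k6 = 0.0041 s⁻¹)

- amounts and yields of product count idle complex too
- the stated concentrations are those of everything mixed, before any reaction; amounts are the same in each set-up
- the feed brings no volume worth counting
- run time (cedar): 2.5 min

- the set-up with the highest amount of product at the outlet or at the end, in percent of the starting material put in ("none" if the first two lie within 2 percentage points) (cedar / oak / ash / elm / none)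
- amount of product at the outlet or at the end, in percent of the starting material put in, cedar
- amount of product at the outlet or at the end, in percent of the starting material put in, oak
- amount of product at the outlet or at the end, in percent of the starting material put in, ash
- amount of product at the outlet or at the end, in percent of the starting material put in, elm

Take elm, the closed flask. Its charge needs 100 turns of each catalyst molecule. The forward way from catalyst intermediate A through B to C costs 0.0382 s at the charge of starting material, far less than the 0.769 s of the release of product from catalyst intermediate C, so I count two waits: that release, and free catalyst finding partner. With the whole charge as product, the equilibrium of the step to idle complex puts idle complex at 0.342 times free catalyst, less than free catalyst itself, so I leave idle complex out of the turn count.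

Now I solve two extreme flasks. In the clean flask, with no product and partner at its charge, a turn takes 1.04 s, and the run allows 144 turns, more than elm needs. In the finished flask, the whole charge is product and partner is down to 0.0480 M. The wait for partner grows, and the return of product onto free catalyst stretches it by one plus c(product) over 0.075 M, so a turn takes 2.59 s and the run allows 57.9 turns, fewer than needed.

Elm passes from the first state towards the second, and time adds up turn by turn, so I join them by the mean turn time, the arithmetic mean of the two turn times, 1.81 s. That gives 82.8 % for elm. Oak, the tank, makes its turns at outlet composition, so the finished flask gives it a floor, 58.0 %, and elm's mean turn is shorter. I put elm above oak and do not reckon the dosed flasks, cedar and ash.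

The forecast names elm and starts from this: “Turnover is limited by C → free catalyst + product”. The simulation names elm.

| Flask | Forecast | Simulation |
|---|---|---|
| cedar | 66.5 % | 66.7 % |
| oak | 66.2 % | 66.0 % |
| ash | 62 % | 61.6 % |
| elm | 83.5 % | 84.2 % |

Given ten times the time, elm reaches 99.9 %; its shortfall at 2.5 min comes from the time allowed and the return of free catalyst and product into catalyst intermediate C, acting together. With that return struck out, elm gives 93.4 %, which closes a part of the gap. Now read elm at 1.0 min: 1.81 s gives 33.1 % and 1.04 s gives 57.8 %, and since this flask has not gone the whole way, I expect it between them. It gives 44.6 %.

All constants belong to no real substance, and the outcome is calculated.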